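## The problem

Germacrane numbering is used throughout (ring carbons C1–C10, C14 on C10, C15 on C4, C11 on C7 carrying the lactone carbonyl C12 and the methylene C13, lactone oxygen on C8; TBS = tert-butyldimethylsilyl, TES = triethylsilyl). Target 30 is a ten-membered carbocycle with two trisubstituted alkenes of opposite ring geometry, C1=C10 cis in the ring (E by the sequence rule) and C4=C5 trans in the ring (Z), so a synthesis has to close a strained medium ring and fix two alkene geometries in the same event. Each alkene carries an oxidised one-carbon branch that ends differently acylated (acetate on C14, 2-(hydroxymethyl)acrylate on C15), so the two carbons must be distinguishable from the moment they enter. The only stereocentres are the adjacent C7 (R) and C8 (S) of the trans-fused α-methylene-γ-butyrolactone; one can set the other, since a syn addition across a C7=C8 alkene gives the trans relation, but neither can be expected to control the alkene geometries. The methylene lactone and the hydroxymethylacrylate are Michael acceptors, the allylic esters are base-labile, and the cyclodeca-1,5-diene is prone to acid-induced transannular cyclisation and to Cope rearrangement on strong heating, so acceptors and acyl groups must arrive late under near-neutral conditions. The enabling feature is the 1,5-diene C10=C1–C2–C3–C4=C5: joining C1 to C4 and C5 to C10 turns it into a cyclobutane fused to a six-membered ring (C5–C10) and to a four-membered ring (C1–C4), and because C14 can be an ester, the six-membered half is a cyclohex-1-enecarboxylate able to add photochemically to a cyclobutene.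

## Retrosynthesis

**C15 ester.** The O–acyl bond at C15 of 30 is cut first, giving hydroxy lactone 25 and the silyl-protected acid 28 (by way of the protected ester 29). The hydroxymethylacrylate is the most fragile unit and would survive neither hydride nor base. The forward reaction is a carbodiimide esterification of the only free hydroxyl and a buffered fluoride desilylation.

**Lactone.** In 25 the C12–O8 bond and the C11=C13 bond are cut, leading back through acrylic acid 23 and enal 22 to aldehyde 20, in which C7 carries a CH2–CHO arm. Methylenating an aldehyde (Mannich, then elimination) and oxidising it to the acid is preferred to enolate methylenation of a preformed lactone, which the C14 acetate would not tolerate. It is also preferred to carbonylative closure of a C11 alkyne, which needs PdCl2 (a divalent palladium salt of the kind known to promote Cope rearrangement of 1,5-dienes) and a basic alkyne homologation. The price is that C12 must be carried from the start as a protected primary alcohol. The forward steps must spare an allylic acetate, two TBS ethers and the diene.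

**C14.** Aldehyde 20 comes from acetate 18 (direct oxidation of a primary TES ether), 18 from allylic alcohol 17, and 17 from the ten-membered dienoate 16. C14 is kept as the methyl ester up to 16 because the ester is the chromophore of the key step and the control element of the ring opening. It is reduced immediately afterwards, while no other carbonyl group is present.

**Ring opening.** Reconnecting C1–C4 and C5–C10 in 16 gives the cis-anti-cis tricycle 15, which contains a bicyclo[2.2.0]hexane. This is preferred to any closure of the ten-membered ring from an open chain because strain release, not high dilution, drives the ring formation. The precursor is a compact tricycle whose four cyclobutane stereocentres need not be controlled individually. The forward reaction must cleave C5–C10 and not C2–C3, and must deliver C1=C10 cis and C4=C5 trans.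

**Key step.** The cyclobutane C10–C1–C4–C5 of 15 is cut into the cyclohexenecarboxylate 10 and the cyclobutene 14. The alternative pairing (ketone in the six-membered ring, ester on the cyclobutene) would leave a ring carbonyl to remove. Here the chromophore carbon is C14 itself and C15 arrives on the cyclobutene, already differentiated as a silyl ether. The photocycloaddition must be head-to-tail and cis-anti-cis; which face of 10 is used does not matter.

**Stereocentres.** The C8 silyl ether 10 comes from alcohol 9, obtained by lipase resolution of racemic 8. The C8–O and C7–H bonds of 8 are cut to the cyclohexa-1,4-diene 6. Syn hydroboration of the trisubstituted C7=C8 alkene sets the trans relation in one step, and the electron-poor enoate alkene is left alone.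

**Six-membered ring.** Diene ester 6 is cut at C5–C6 and C9–C10 into diene 4 and methyl propiolate 5. The propiolate delivers C14 at the ester level, so no later oxidation of C14 is needed. Diene 4 comes from alkyne 2 and ethylene 3 by enyne metathesis, and 2 from but-3-yn-1-ol 1.

**Small fragments.** Cyclobutene 14 comes from alcohol 13, acid 12 and the commercial bromo ester 11. Acid 28 comes from ester 27 and ethyl 2-(hydroxymethyl)acrylate 26.

## Roads not taken

**Alternative 1:** Cut C2–C3, C6–C7 and C8–C9. Ni(cod)2 (zerovalent nickel) with a phosphine would couple two molecules of diene A2 with ynone A3 to give the cyclodeca-1,4,7-triene A1 in one step.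
- Merits: the whole carbocycle with both oxygenated branches is assembled from three small pieces, and the nickel template gives the ring-cis C1=C10 and ring-trans C4=C5 geometry. In step count to the ring this road is clearly better than the chosen plan.
- Weak points: two unsymmetrical dienes can pair in several orientations and the ynone can insert in two, so regioisomeric trienes are expected. C14 and C15 arrive as identical silyl ethers. The C7=C8 enone must be converted on a flexible ring with two doubly allylic positions into the trans C7–H/C8–O pattern, and C12 must still be added to the acetyl group. Nothing in the sequence sets absolute configuration.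
- Comparison: the chosen plan is longer, but both ring-forming bonds are regiochemically defined, C14 and C15 are differentiated from the outset, and C7/C8 are set on a six-membered ring before the ring is expanded.

**Alternative 2:** Form C2–C3 while C5–C10 breaks. The potassium alkoxide of the cis-1-vinyl-2-alkenylcyclohexanol A5 (KH, 18-crown-6) would undergo anionic oxy-Cope rearrangement, and the C10 enolate would be trapped with PhNTf2 as the dienyl triflate A4.
- Merits: it uses the same six-to-ten ring expansion logic as the chosen plan but runs near room temperature, so onward Cope rearrangement is no concern. This ring expansion is milder and better established for germacranes than the thermolysis chosen here.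
- Weak points: A5 needs two further stereocentres (C5, C10) set in a defined cis relation next to an epimerisable ketone precursor. Alkene geometry depends on a chair-versus-boat choice. C14 is absent and must be added by palladium-catalysed carbonylation on the ten-membered triflate in the presence of the 1,5-diene.
- Comparison: the chosen plan sets against the milder ring expansion a precursor whose extra stereocentres only need the cis-anti-cis relation, and a C14 that is already in place as the ester.

**Alternative 3:** Cut C6–C7. Pd(PPh3)4 (zerovalent palladium) would ionise the allylic carbonate of the open-chain β-keto ester A7, and C7 would attack the π-allyl terminus C6 under high dilution to give the ten-membered β-keto ester A6. A dynamic kinetic hydrogenation (RuCl2[BINAP]-type catalyst, as the single enantiomer matched to the required configuration) would then set C7 and C8.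
- Merits: absolute and relative configuration come from one catalytic step with no material discarded, which is better than the resolution used in the chosen plan. Both alkenes are made in the open chain by ordinary olefination.
- Weak points: closing a ten-membered ring by allylic alkylation works against entropy and transannular strain, with oligomerisation and attack at the other allyl terminus as competitors. Syn/anti isomerisation of the π-allyl can erode the C4=C5 geometry. The Z-trisubstituted C1=C10 alkene must be built acyclically. The trans-selective dynamic hydrogenation is established for five- to seven-membered β-keto esters, not for a ten-membered one with two alkenes. The C11 ester still lacks C12.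
- Comparison: the chosen plan forms the ring with strain release and takes both alkene geometries from one cycloreversion. In return it accepts a resolution and a selectivity risk in the ring opening.

Key step: step 10

Assumption: the lipase of step 5 follows the usual size-based preference for secondary alcohols, so the unreacted alcohol is the (4R,5S) enantiomer. If the preference were reversed, the acetate fraction would be carried on after methanolysis.

Remark on step 10: the trans substituents of enoate 10 sit at the homoallylic carbons and do not differentiate its two faces, so photoadduct 15 is expected as a pair of cis-anti-cis facial isomers. They share the number 15 and are carried into step 11 unseparated. The structure given is the isomer with the ester trans to the silyloxy group on germacrane C8; the other has all four cyclobutane centres inverted.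

## Route

Step 1
Reactants: 1 but-3-yn-1-ol
Product: 2 (but-3-yn-1-yloxy)triethylsilane
Conditions: Et3SiCl, imidazole, CH2Cl2, 0 °C to rt
Reagents that add atoms: chlorotriethylsilane, CC[Si](Cl)(CC)CC
Why: Routine silylation of a primary alcohol; the TES ether is chosen because a primary TES ether can later be oxidised directly to the aldehyde beside TBS ethers.

Step 2
Reactants: 2 (but-3-yn-1-yloxy)triethylsilane; 3 ethylene
Product: 4 2-[2-(triethylsilyloxy)ethyl]buta-1,3-diene
Conditions: ethylene (1 atm), second-generation Grubbs catalyst RuCl2(=CHPh)(H2IMes)(PCy3) (5 mol%), toluene, 80 °C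
Reagents that add atoms: none
Why: Cross enyne metathesis of a terminal alkyne with ethylene gives the 2-substituted buta-1,3-diene with every atom of both partners retained; homopropargylic ethers are standard substrates.

Step 3
Reactants: 4 2-[2-(triethylsilyloxy)ethyl]buta-1,3-diene; 5 methyl propiolate
Product: 6 methyl 4-[2-(triethylsilyloxy)ethyl]cyclohexa-1,4-diene-1-carboxylate
Conditions: EtAlCl2 (0.3 equiv), CH2Cl2, −78 to −20 °C
Reagents that add atoms: none
Why: Lewis-acid-promoted Diels–Alder reaction of a 2-substituted diene with an alkynoate; the diene terminus next to the substituted carbon bonds to the β-carbon of the complexed propiolate, so the 1,4-disubstituted ("para") cyclohexa-1,4-diene should dominate. No stereocentre is formed and C14 enters as the ester.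

Step 4
Reactants: 6 methyl 4-[2-(triethylsilyloxy)ethyl]cyclohexa-1,4-diene-1-carboxylate
Product: 8 racemic methyl trans-5-hydroxy-4-[2-(triethylsilyloxy)ethyl]cyclohex-1-ene-1-carboxylate, via trans-alkylborane 7 (not isolated)
Conditions: 9-BBN (1.3 equiv), THF, 0 to 60 °C; then NaBO3·4H2O, H2O, rt
Reagents that add atoms: sodium perborate, [Na+].[O-]OB=O
Why: Hydroboration–oxidation; the hindered borane adds only to the electron-rich trisubstituted alkene, boron at the less substituted C8, and leaves the enoate untouched. Syn addition followed by oxidation with retention places the C8 hydroxyl trans to the C7 side chain (racemic).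

Step 5
Reactants: 8 racemic methyl trans-5-hydroxy-4-[2-(triethylsilyloxy)ethyl]cyclohex-1-ene-1-carboxylate
Product: 9 methyl (4R,5S)-5-hydroxy-4-[2-(triethylsilyloxy)ethyl]cyclohex-1-ene-1-carboxylate
Conditions: Candida antarctica lipase B (immobilised), vinyl acetate, t-BuOMe, 30 °C, stopped just past half conversion
Reagents that add atoms: none
Why: Lipase-catalysed kinetic resolution by transesterification of a trans-2-substituted cyclohexanol; the size rule (the ring carbon bearing the side chain is the large group) predicts acylation of the (5R) alcohol, leaving (4R,5S)-9, whose enantiomeric purity rises as conversion passes one half. This step fixes the absolute configuration of C7 and C8.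

Step 6
Reactants: 9 methyl (4R,5S)-5-hydroxy-4-[2-(triethylsilyloxy)ethyl]cyclohex-1-ene-1-carboxylate
Product: 10 methyl (4R,5S)-5-(TBSO)-4-[2-(TESO)ethyl]cyclohex-1-ene-1-carboxylate
Conditions: TBSOTf, 2,6-lutidine, CH2Cl2, −78 to 0 °C
Reagents that add atoms: tert-butyldimethylsilyl triflate, CC(C)(C)[Si](C)(C)OS(=O)(=O)C(F)(F)F
Why: Silylation of the secondary alcohol with a silyl triflate; the TES ether and the enoate are inert, and the TBS ether keeps O8 from lactonising onto C14 in the later tricycle.

Step 7
Reactants: 11 ethyl 1-bromocyclobutane-1-carboxylate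
Product: 12 cyclobut-1-ene-1-carboxylic acid
Conditions: KOH, toluene, reflux; then aq. HCl, 0 °C
Reagents that add atoms: potassium hydroxide, [K+].[OH-]
Why: Base-induced dehydrobromination of the tertiary α-bromo ester with concurrent saponification; the acid is used at once because it polymerises on standing.

Step 8
Reactants: 12 cyclobut-1-ene-1-carboxylic acid
Product: 13 cyclobut-1-en-1-ylmethanol
Conditions: LiAlH4, Et2O, 0 °C
Reagents that add atoms: none
Why: 1,2-Reduction of an alkyl-substituted α,β-unsaturated acid to the allylic alcohol, as for other cycloalk-1-enecarboxylic acids.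

Step 9
Reactants: 13 cyclobut-1-en-1-ylmethanol
Product: 14 tert-butyl(cyclobut-1-en-1-ylmethoxy)dimethylsilane
Conditions: TBSCl, imidazole, CH2Cl2, rt
Reagents that add atoms: tert-butylchlorodimethylsilane, CC(C)(C)[Si](C)(C)Cl
Why: Routine silylation; a non-aromatic silyl ether is chosen so that the cyclobutene carries no competing chromophore.

Step 10
Reactants: 10 methyl (4R,5S)-5-(TBSO)-4-[2-(TESO)ethyl]cyclohex-1-ene-1-carboxylate; 14 tert-butyl(cyclobut-1-en-1-ylmethoxy)dimethylsilane
Product: 15 methyl cis-anti-cis-9-(TBSO)-5-[(TBSO)methyl]-8-[2-(TESO)ethyl]tricyclo[4.4.0.0(2,5)]decane-1-carboxylate (pair of facial isomers, not separated; the isomer with the ester trans to the silyloxy group on germacrane C8 is drawn)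
Conditions: hν (medium-pressure Hg lamp, Pyrex filter, λ > 290 nm), acetone (solvent and triplet sensitiser), 14 (5 equiv), Ar, −20 °C
Reagents that add atoms: none
Why: Acetone passes triplet energy to enoate 10, whose twisted triplet adds to the strained alkene of 14 to give a triplet 1,4-biradical that, after intersystem crossing, collapses to the cyclobutane C10–C1–C4–C5, forming the σ bonds C1–C10 and C4–C5. The closest known reaction type is the sensitised [2+2] photocycloaddition of cyclic enones and enoates to cyclobutenes and other simple alkenes. The one new ring, the central cyclobutane, closes by radical–radical combination of the biradical in an intermolecular stepwise [2+2], creating the bicyclo[2.2.0]hexane. The step needs head-to-tail regiochemistry (C1–H to the ester-bearing C10, substituted C4 to C5); this follows the usual preference of electron-rich alkenes, and biradicals leading to the other orientation would have to join the two fully substituted carbons C10 and C4 and should revert. C10 and C5 are cis because a four-membered ring closes cis onto the six-membered ring from the relaxed biradical. C1 and C4 are cis because the cyclobutene ring is retained. The anti relation follows from the cyclobutene approaching with its CH2–CH2 bridge turned away from the six-membered ring. The face relative to C7/C8 is not controlled, so 15 is expected as two cis-anti-cis facial isomers that are carried on together, which is harmless because all four new centres become trigonal in step 11; excess 14 and low temperature limit enoate dimerisation.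

Step 11
Reactants: 15 the cis-anti-cis photoadduct (both facial isomers as obtained)
Product: 16 methyl (1(10)E,4Z,7R,8S)-8-(TBSO)-4-[(TBSO)methyl]-7-[2-(TESO)ethyl]cyclodeca-1(10),4-diene-10-carboxylate (germacrane numbering; C1=C10 cis in the ring, C4=C5 trans in the ring)
Conditions: mesitylene (0.01 M, degassed), BHT (cat.), sealed base-washed glass tube, 185 °C
Reagents that add atoms: none
Why: Thermal cycloreversion of the bicyclo[2.2.0]hexane: homolysis of the strained central bond C1–C4 gives a cyclohexane-1,4-diyl, which cleaves C5–C10 and not C2–C3 because only that cleavage brings the new C1=C10 bond into conjugation with the ester. In the chair form of the diyl the ester on quaternary C10 sits equatorial and H5 axial, so C9 ends cis to C2 and C6 trans to C3, which is the required cis,trans diene from either facial isomer of 15. The conjugated ester also disfavours onward Cope rearrangement, which would deconjugate it.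

Step 12
Reactants: 16 the ten-membered dienoate
Product: 17 (1(10)E,4Z,7R,8S)-8-(TBSO)-4-[(TBSO)methyl]-10-(hydroxymethyl)-7-[2-(TESO)ethyl]cyclodeca-1(10),4-diene
Conditions: i-Bu2AlH (2.5 equiv), CH2Cl2, −78 °C; aq. potassium sodium tartrate work-up
Reagents that add atoms: none
Why: 1,2-Reduction of the only carbonyl group, a conjugated ester, to the C14 allylic alcohol; silyl ethers and alkene geometry are unaffected.

Step 13
Reactants: 17 the C14 allylic alcohol
Product: 18 (1(10)E,4Z,7R,8S)-10-(acetoxymethyl)-8-(TBSO)-4-[(TBSO)methyl]-7-[2-(TESO)ethyl]cyclodeca-1(10),4-diene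
Conditions: Ac2O, pyridine, DMAP (cat.), CH2Cl2, 0 °C to rt
Reagents that add atoms: acetic anhydride, CC(=O)OC(C)=O
Why: Acetylation of the only free hydroxyl; C14 is now in its final form and remains distinct from the silylated C15.

Step 14
Reactants: 18 the C14 acetate
Product: 20 [(1(10)E,4Z,7R,8S)-10-(acetoxymethyl)-8-(TBSO)-4-[(TBSO)methyl]cyclodeca-1(10),4-dien-7-yl]acetaldehyde, via primary alcohol 19 (not isolated)
Conditions: (COCl)2, DMSO, CH2Cl2, −78 to −40 °C; then Et3N, −78 °C to rt
Reagents that add atoms: none
Why: Swern oxidation applied directly to a primary TES ether: the activated sulfonium species cleaves the primary TES ether in situ and the liberated alcohol is oxidised, while the secondary and allylic TBS ethers and the acetate survive. C7 is β to the new aldehyde and cannot epimerise.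

Step 15
Reactants: 20 the C12 aldehyde
Product: 22 2-[(1(10)E,4Z,7R,8S)-10-(acetoxymethyl)-8-(TBSO)-4-[(TBSO)methyl]cyclodeca-1(10),4-dien-7-yl]prop-2-enal, via Mannich base 21 (not isolated)
Conditions: CH2=NMe2+ I− (Eschenmoser's salt), Et3N, CH2Cl2, rt
Reagents that add atoms: N,N-dimethylmethyleneiminium iodide, C=[N+](C)C.[I-]
Why: Mannich reaction of the aldehyde at C11 followed by β-elimination of dimethylamine (aldehyde α-methylenation) installs C13 under mild amine conditions that the acetate tolerates.

Step 16
Reactants: 22 the α-methylene aldehyde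
Product: 23 2-[(1(10)E,4Z,7R,8S)-10-(acetoxymethyl)-8-(TBSO)-4-[(TBSO)methyl]cyclodeca-1(10),4-dien-7-yl]prop-2-enoic acid
Conditions: NaClO2, NaH2PO4, 2-methyl-2-butene (excess), t-BuOH–H2O, 0 °C to rt
Reagents that add atoms: sodium chlorite, [Na+].[O-]Cl=O
Why: Pinnick oxidation of the enal to the acrylic acid; the hypochlorous acid formed is scavenged by 2-methyl-2-butene, so the ring alkenes are spared.

Step 17
Reactants: 23 the acrylic acid
Product: 25 (1(10)E,4Z,7R,8S)-14-acetoxy-15-hydroxygermacra-1(10),4,11(13)-trien-12,8-olide, via dihydroxy acid 24 (not isolated)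
Conditions: HF·pyridine, pyridine, THF, 0 °C to rt
Reagents that add atoms: none
Why: Buffered fluoride removes both TBS ethers; the freed C8 hydroxyl closes onto the C12 acid (5-exo-trig lactonisation) to give the trans-fused α-methylene lactone without touching C7 or C8, and C15 emerges as the only free hydroxyl.

Step 18
Reactants: 26 ethyl 2-(hydroxymethyl)acrylate
Product: 27 ethyl 2-[(TBSO)methyl]prop-2-enoate
Conditions: TBSCl, imidazole, CH2Cl2, 0 °C to rt
Reagents that add atoms: tert-butylchlorodimethylsilane, CC(C)(C)[Si](C)(C)Cl
Why: Routine silylation; it prevents self-esterification of the hydroxy acid in step 20.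

Step 19
Reactants: 27 ethyl 2-[(TBSO)methyl]prop-2-enoate
Product: 28 2-[(TBSO)methyl]prop-2-enoic acid
Conditions: LiOH, THF–H2O, 0 °C to rt; then aq. HCl to pH 4
Reagents that add atoms: lithium hydroxide, [Li+].[OH-]
Why: Saponification of a 2-substituted acrylate; the primary TBS ether is stable to cold aqueous hydroxide.

Step 20
Reactants: 25 the hydroxy lactone; 28 2-[(TBSO)methyl]prop-2-enoic acid
Product: 29 (1(10)E,4Z,7R,8S)-14-acetoxy-15-{2-[(TBSO)methyl]acryloyloxy}germacra-1(10),4,11(13)-trien-12,8-olide
Conditions: EDC·HCl, DMAP (cat.), CH2Cl2, 0 °C to rt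
Reagents that add atoms: none
Why: Steglich esterification of the single primary allylic alcohol; the conditions are near neutral and leave the methylene lactone and the acetate intact.

Step 21
Reactants: 29 the silyl-protected target
Product: 30 (1(10)E,4Z,7R,8S)-14-acetoxy-15-[2-(hydroxymethyl)acryloyloxy]germacra-1(10),4,11(13)-trien-12,8-olide (CNP0126545.1)
Conditions: HF·pyridine, pyridine, THF, 0 °C
Reagents that add atoms: none
Why: Buffered fluoride cleavage of a primary TBS ether; the medium is neither basic enough for acyl migration or conjugate addition nor acidic enough for transannular cyclisation.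

## Compound list

1 | but-3-yn-1-ol | C#CCCO | starting material
2 | (but-3-yn-1-yloxy)triethylsilane | C#CCCO[Si](CC)(CC)CC | intermediate
3 | ethylene | C=C | starting material
4 | 2-[2-(triethylsilyloxy)ethyl]buta-1,3-diene | C=CC(=C)CCO[Si](CC)(CC)CC | intermediate
5 | methyl propiolate | C#CC(=O)OC | starting material
6 | methyl 4-[2-(triethylsilyloxy)ethyl]cyclohexa-1,4-diene-1-carboxylate | COC(=O)C1=CCC(CCO[Si](CC)(CC)CC)=CC1 | intermediate
7 | methyl trans-5-(9-borabicyclo[3.3.1]nonan-9-yl)-4-[2-(triethylsilyloxy)ethyl]cyclohex-1-ene-1-carboxylate (racemic, one enantiomer drawn) | COC(=O)C1=CC[C@H](CCO[Si](CC)(CC)CC)[C@@H](B2C3CCCC2CCC3)C1 | intermediate (not isolated)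
8 | methyl trans-5-hydroxy-4-[2-(triethylsilyloxy)ethyl]cyclohex-1-ene-1-carboxylate (racemate, one enantiomer drawn) | COC(=O)C1=CC[C@H](CCO[Si](CC)(CC)CC)[C@@H](O)C1 | intermediate
9 | methyl (4R,5S)-5-hydroxy-4-[2-(triethylsilyloxy)ethyl]cyclohex-1-ene-1-carboxylate (single enantiomer) | COC(=O)C1=CC[C@H](CCO[Si](CC)(CC)CC)[C@@H](O)C1 | intermediate
10 | methyl (4R,5S)-5-(tert-butyldimethylsilyloxy)-4-[2-(triethylsilyloxy)ethyl]cyclohex-1-ene-1-carboxylate | COC(=O)C1=CC[C@H](CCO[Si](CC)(CC)CC)[C@@H](O[Si](C)(C)C(C)(C)C)C1 | intermediate
11 | ethyl 1-bromocyclobutane-1-carboxylate | CCOC(=O)C1(Br)CCC1 | starting material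
12 | cyclobut-1-ene-1-carboxylic acid | OC(=O)C1=CCC1 | intermediate
13 | cyclobut-1-en-1-ylmethanol | OCC1=CCC1 | intermediate
14 | tert-butyl(cyclobut-1-en-1-ylmethoxy)dimethylsilane | CC(C)(C)[Si](C)(C)OCC1=CCC1 | intermediate
15 | methyl cis-anti-cis-9-(TBSO)-5-[(TBSO)methyl]-8-[2-(TESO)ethyl]tricyclo[4.4.0.0(2,5)]decane-1-carboxylate, germacrane C7 R and C8 S (pair of facial isomers carried on together; drawn: ester trans to the silyloxy group on germacrane C8) | COC(=O)[C@@]12C[C@H](O[Si](C)(C)C(C)(C)C)[C@@H](CCO[Si](CC)(CC)CC)C[C@@H]1[C@@]1(CO[Si](C)(C)C(C)(C)C)CC[C@@H]21 | intermediate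
16 | methyl (1(10)E,4Z,7R,8S)-8-(TBSO)-4-[(TBSO)methyl]-7-[2-(TESO)ethyl]cyclodeca-1(10),4-diene-10-carboxylate | CC(C)(C)[Si](C)(C)OC/C1=C\C[C@H](CCO[Si](CC)(CC)CC)[C@@H](O[Si](C)(C)C(C)(C)C)C/C(C(=O)OC)=C\CC1 | intermediate
17 | (1(10)E,4Z,7R,8S)-8-(TBSO)-4-[(TBSO)methyl]-10-(hydroxymethyl)-7-[2-(TESO)ethyl]cyclodeca-1(10),4-diene | CC(C)(C)[Si](C)(C)OC/C1=C\C[C@H](CCO[Si](CC)(CC)CC)[C@@H](O[Si](C)(C)C(C)(C)C)C/C(CO)=C\CC1 | intermediate
18 | (1(10)E,4Z,7R,8S)-10-(acetoxymethyl)-8-(TBSO)-4-[(TBSO)methyl]-7-[2-(TESO)ethyl]cyclodeca-1(10),4-diene | CC(C)(C)[Si](C)(C)OC/C1=C\C[C@H](CCO[Si](CC)(CC)CC)[C@@H](O[Si](C)(C)C(C)(C)C)C/C(COC(C)=O)=C\CC1 | intermediate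
19 | 2-[(1(10)E,4Z,7R,8S)-10-(acetoxymethyl)-8-(TBSO)-4-[(TBSO)methyl]cyclodeca-1(10),4-dien-7-yl]ethanol | CC(C)(C)[Si](C)(C)OC/C1=C\C[C@H](CCO)[C@@H](O[Si](C)(C)C(C)(C)C)C/C(COC(C)=O)=C\CC1 | intermediate (not isolated)
20 | [(1(10)E,4Z,7R,8S)-10-(acetoxymethyl)-8-(TBSO)-4-[(TBSO)methyl]cyclodeca-1(10),4-dien-7-yl]acetaldehyde | CC(C)(C)[Si](C)(C)OC/C1=C\C[C@H](CC=O)[C@@H](O[Si](C)(C)C(C)(C)C)C/C(COC(C)=O)=C\CC1 | intermediate
21 | 3-(dimethylamino)-2-[(1(10)E,4Z,7R,8S)-10-(acetoxymethyl)-8-(TBSO)-4-[(TBSO)methyl]cyclodeca-1(10),4-dien-7-yl]propanal (C11 epimers) | CC(C)(C)[Si](C)(C)OC/C1=C\C[C@H](C(CN(C)C)C=O)[C@@H](O[Si](C)(C)C(C)(C)C)C/C(COC(C)=O)=C\CC1 | intermediate (not isolated)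
22 | 2-[(1(10)E,4Z,7R,8S)-10-(acetoxymethyl)-8-(TBSO)-4-[(TBSO)methyl]cyclodeca-1(10),4-dien-7-yl]prop-2-enal | CC(C)(C)[Si](C)(C)OC/C1=C\C[C@H](C(=C)C=O)[C@@H](O[Si](C)(C)C(C)(C)C)C/C(COC(C)=O)=C\CC1 | intermediate
23 | 2-[(1(10)E,4Z,7R,8S)-10-(acetoxymethyl)-8-(TBSO)-4-[(TBSO)methyl]cyclodeca-1(10),4-dien-7-yl]prop-2-enoic acid | CC(C)(C)[Si](C)(C)OC/C1=C\C[C@H](C(=C)C(=O)O)[C@@H](O[Si](C)(C)C(C)(C)C)C/C(COC(C)=O)=C\CC1 | intermediate
24 | 2-[(1(10)E,4Z,7R,8S)-10-(acetoxymethyl)-8-hydroxy-4-(hydroxymethyl)cyclodeca-1(10),4-dien-7-yl]prop-2-enoic acid | OC/C1=C\C[C@H](C(=C)C(=O)O)[C@@H](O)C/C(COC(C)=O)=C\CC1 | intermediate (not isolated)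
25 | (1(10)E,4Z,7R,8S)-14-acetoxy-15-hydroxygermacra-1(10),4,11(13)-trien-12,8-olide | OC/C1=C\C[C@@H]2C(=C)C(=O)O[C@H]2C/C(COC(C)=O)=C\CC1 | intermediate
26 | ethyl 2-(hydroxymethyl)acrylate | C=C(CO)C(=O)OCC | starting material
27 | ethyl 2-[(tert-butyldimethylsilyloxy)methyl]prop-2-enoate | C=C(CO[Si](C)(C)C(C)(C)C)C(=O)OCC | intermediate
28 | 2-[(tert-butyldimethylsilyloxy)methyl]prop-2-enoic acid | C=C(CO[Si](C)(C)C(C)(C)C)C(=O)O | intermediate
29 | (1(10)E,4Z,7R,8S)-14-acetoxy-15-{2-[(TBSO)methyl]acryloyloxy}germacra-1(10),4,11(13)-trien-12,8-olide | C=C(CO[Si](C)(C)C(C)(C)C)C(=O)OC/C1=C\C[C@@H]2C(=C)C(=O)O[C@H]2C/C(COC(C)=O)=C\CC1 | intermediate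
30 | (1(10)E,4Z,7R,8S)-14-acetoxy-15-[2-(hydroxymethyl)acryloyloxy]germacra-1(10),4,11(13)-trien-12,8-olide (CNP0126545.1) | C=C(CO)C(=O)OC/C1=C\C[C@@H]2C(=C)C(=O)O[C@H]2C/C(COC(C)=O)=C\CC1 | target

## Step count and least certain steps

Total: 21 steps. Longest linear sequence: 16 steps (steps 1–6, 10–17, 20, 21).

**Step 10 (key step).** The likeliest failure is unproductive decay of the twisted enoate triplet, with enoate dimerisation or hydrogen abstraction, outrunning capture by the cyclobutene, because an ester is a weaker triplet chromophore than a ketone. A second risk is closure of part of the biradical to trans-fused or syn adducts, and a third is consumption of the cyclobutene by oxetane formation with excited acetone. Fallback: exchange the ester for a proven enone chromophore on the same carbon, which absorbs above 300 nm without a sensitiser, and restore the ester afterwards. From 10, Me(MeO)NH·HCl and i-PrMgCl give the Weinreb amide F1, and MeMgBr gives the methyl ketone F2 (a 1-acetylcyclohexene). Irradiation of F2 with 14 gives the tricyclic methyl ketone F3 (drawn in the same facial series as 15). Haloform cleavage with NaOBr, which is clean because the other α-carbon is quaternary, gives the tricyclic acid F4, and Me3SiCHN2 in methanol returns the route at 15.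

**Step 11.** The likeliest failure is loss of geometric control in the second bond cleavage (the diyl fragmenting through the other chair or the boat), or onward Cope rearrangement of the product at the temperature needed for ring opening. Fallback: place the C1=C10 geometry under thermodynamic control through the aldehyde. From 15, i-Bu2AlH gives the tricyclic carbinol F5 and Dess–Martin periodinane the tricyclic aldehyde F6. Thermolysis of F6 gives the ten-membered enal F7; 2-substituted enals equilibrate readily (catalytic thiol or I2) to the E isomer, which is the ring-cis geometry. NaBH4 with CeCl3·7H2O then reduces F7 to 17, where the route is rejoined and step 12 is skipped.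

**Step 5.** The likeliest failure is insufficient discrimination between the enantiomers by the lipase, because the two ring branches flanking the carbinol differ only moderately in size. Fallback: covalent resolution. From 8, (S)-O-methylmandelic acid with DCC and DMAP gives the diastereomeric esters F8 (from the 4R,5S alcohol) and F9 (from its enantiomer), which are separated by chromatography or crystallisation. Methanolysis of F8 with K2CO3 in methanol returns 9.

**Step 3.** The likeliest failure is erosion of regioselectivity (bonding of the propiolate in the reversed orientation) or Lewis-acid cleavage of the TES ether and oligomerisation of the diene. Fallback: catalyst-controlled regiochemistry through a metallacycle instead of a Lewis-acid-polarised transition state. From 4 and 5, the cobalt-catalysed [4+2] cycloaddition of 2-substituted dienes with terminal alkynes (CoBr2(dppe), Zn, ZnI2, CH2Cl2, rt) would give 6 directly under neutral conditions.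

## Further compounds

F1 | step 10 | (4R,5S)-5-(TBSO)-N-methoxy-N-methyl-4-[2-(TESO)ethyl]cyclohex-1-ene-1-carboxamide | CON(C)C(=O)C1=CC[C@H](CCO[Si](CC)(CC)CC)[C@@H](O[Si](C)(C)C(C)(C)C)C1
F2 | step 10 | 1-[(4R,5S)-5-(TBSO)-4-[2-(TESO)ethyl]cyclohex-1-en-1-yl]ethan-1-one | CC(=O)C1=CC[C@H](CCO[Si](CC)(CC)CC)[C@@H](O[Si](C)(C)C(C)(C)C)C1
F3 | step 10 | cis-anti-cis-1-acetyl-9-(TBSO)-5-[(TBSO)methyl]-8-[2-(TESO)ethyl]tricyclo[4.4.0.0(2,5)]decane (facial series of 15) | CC(=O)[C@@]12C[C@H](O[Si](C)(C)C(C)(C)C)[C@@H](CCO[Si](CC)(CC)CC)C[C@@H]1[C@@]1(CO[Si](C)(C)C(C)(C)C)CC[C@@H]21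
F4 | step 10 | cis-anti-cis-9-(TBSO)-5-[(TBSO)methyl]-8-[2-(TESO)ethyl]tricyclo[4.4.0.0(2,5)]decane-1-carboxylic acid | OC(=O)[C@@]12C[C@H](O[Si](C)(C)C(C)(C)C)[C@@H](CCO[Si](CC)(CC)CC)C[C@@H]1[C@@]1(CO[Si](C)(C)C(C)(C)C)CC[C@@H]21
F5 | step 11 | [cis-anti-cis-9-(TBSO)-5-[(TBSO)methyl]-8-[2-(TESO)ethyl]tricyclo[4.4.0.0(2,5)]decan-1-yl]methanol | OC[C@@]12C[C@H](O[Si](C)(C)C(C)(C)C)[C@@H](CCO[Si](CC)(CC)CC)C[C@@H]1[C@@]1(CO[Si](C)(C)C(C)(C)C)CC[C@@H]21
F6 | step 11 | cis-anti-cis-9-(TBSO)-5-[(TBSO)methyl]-8-[2-(TESO)ethyl]tricyclo[4.4.0.0(2,5)]decane-1-carbaldehyde | O=C[C@@]12C[C@H](O[Si](C)(C)C(C)(C)C)[C@@H](CCO[Si](CC)(CC)CC)C[C@@H]1[C@@]1(CO[Si](C)(C)C(C)(C)C)CC[C@@H]21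
F7 | step 11 | (1(10)E,4Z,7R,8S)-8-(TBSO)-4-[(TBSO)methyl]-7-[2-(TESO)ethyl]cyclodeca-1(10),4-diene-10-carbaldehyde | CC(C)(C)[Si](C)(C)OC/C1=C\C[C@H](CCO[Si](CC)(CC)CC)[C@@H](O[Si](C)(C)C(C)(C)C)C/C(C=O)=C\CC1
F8 | step 5 | methyl (4R,5S)-5-{[(2S)-2-methoxy-2-phenylacetyl]oxy}-4-[2-(TESO)ethyl]cyclohex-1-ene-1-carboxylate | COC(=O)C1=CC[C@H](CCO[Si](CC)(CC)CC)[C@@H](OC(=O)[C@@H](OC)c2ccccc2)C1
F9 | step 5 | methyl (4S,5R)-5-{[(2S)-2-methoxy-2-phenylacetyl]oxy}-4-[2-(TESO)ethyl]cyclohex-1-ene-1-carboxylate | COC(=O)C1=CC[C@@H](CCO[Si](CC)(CC)CC)[C@H](OC(=O)[C@@H](OC)c2ccccc2)C1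
F0 | step 3 | none | none
A1 | alternative 1 | 7-acetyl-4,10-bis[(TBSO)methyl]cyclodeca-1(10),4,7-triene (C1=C10 cis, C4=C5 trans, C7=C8 cis) | CC(C)(C)[Si](C)(C)OC/C1=C\C/C(C(C)=O)=C\C/C(CO[Si](C)(C)C(C)(C)C)=C\CC1
A2 | alternative 1 | 2-[(tert-butyldimethylsilyloxy)methyl]buta-1,3-diene | C=CC(=C)CO[Si](C)(C)C(C)(C)C
A3 | alternative 1 | but-3-yn-2-one | CC(=O)C#C
A4 | alternative 2 | ten-membered dienyl triflate (triflate on C10, C7/C8 acetonide, C15 p-methoxybenzyl ether) | COc3ccc(COC/C1=C\C[C@@H]2COC(C)(C)O[C@H]2C/C(OS(=O)(=O)C(F)(F)F)=C\CC1)cc3
A5 | alternative 2 | cis-1-vinyl-2-[3-(p-methoxybenzyloxy)prop-1-en-2-yl]cyclohexanol with trans-fused C7/C8 acetonide (one cis diastereomer drawn) | C=C[C@@]1(O)C[C@@H]2OC(C)(C)OC[C@H]2C[C@H]1C(=C)COCc1ccc(OC)cc1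
A6 | alternative 3 | ten-membered β-keto ester (C8 ketone, methyl ester on C7, C14 TBS ether, C15 p-methoxybenzyl ether) | COC(=O)C1C/C=C(\COCc2ccc(OC)cc2)/CC/C=C(/CO[Si](C)(C)C(C)(C)C)\CC1=O
A7 | alternative 3 | open-chain β-keto ester with C6 allylic methyl carbonate | COC(=O)CC(=O)C/C(CO[Si](C)(C)C(C)(C)C)=C\CC/C(COCc1ccc(OC)cc1)=C/COC(=O)OC
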